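**Retrosynthetic overview**
1. Target 20 ← acid removal of two MOM ethers and one TES ether ← Claisen–Schmidt condensation of 5-acetyl ketone 17 with aldehyde 18 ← OMOM-directed C5 lithiation and acetylation of dihydrobenzofuran 15.
2. The dihydrofuran ring of 15 (O1–C2–C3–C3a–C7a) ← the oxirane ring of 11 (O–CH–CH2) enlarged by the two adjacent carbons of 3-(methoxymethoxy)benzyne 12, forming O1–C7a and C3–C3a in one operation.
3. Enabling feature: O1 and C3 sit on the neighbouring benzene carbons C7a and C3a, and C3a is flanked by the C4 oxygen, which polarises the aryne so that oxygen adds at C7a and the carbanion forms at C3a. The remaining ring atoms O1–C2–C3, with the tertiary carbinol on C2, are a terminal 1,2-epoxy-3-ol.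
4. Epoxide 11 ← nerol 6: Sharpless epoxidation sets both stereocentres, and a thiolate-trapped Payne transposition moves the oxirane to the chain terminus (one inversion at the future C2).
5. Ring order: oxirane (step 3, transposed in steps 4–5), then the dihydrofuran ring by ring expansion of that oxirane (step 7); both benzene rings are purchased.

Key step: step 7

Remark: locants O1, C2, C3, C3a, C4–C7, C7a are those of the 2,3-dihydro-1-benzofuran core of the target; the descriptor at the future C2 changes between 7, 8 and 10 partly through substituent priority, and the SMILES strings are authoritative.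

**Route**

Step 1
Reactants: 1 2-bromobenzene-1,3-diol
Product: 2 2-bromo-3-(methoxymethoxy)phenol
Conditions: NaH (1.0 equiv), MOMCl (1.0 equiv), THF/DMF, 0 °C; chromatography
Reagents that add atoms: chloromethyl methyl ether (MOMCl), COCCl
Why: Williamson O-alkylation of one of the two equivalent phenoxides of 1; the mono-ether is separated from the bis-ether and from unchanged 1, both of which can be recycled.

Step 2
Reactants: 2 2-bromo-3-(methoxymethoxy)phenol
Product: 5 3-(methoxymethoxy)-2-(trimethylsilyl)phenyl trifluoromethanesulfonate, via aryl trimethylsilyl ether 3 (not isolated), via lithium 2-silylphenoxide 4 (not isolated)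
Conditions: HMDS, THF, 70 °C, then evaporation; n-BuLi, THF, −100 °C; Tf2O, −100 → −78 °C
Reagents that add atoms: hexamethyldisilazane, C[Si](C)(C)N[Si](C)(C)C; trifluoromethanesulfonic anhydride, O=S(=O)(OS(=O)(=O)C(F)(F)F)C(F)(F)F
Why: O-silylation, bromine–lithium exchange and retro-Brook migration of silicon from oxygen to the lithiated carbon give the C-silyl phenoxide, which is trapped as the triflate, the standard sequence from 2-bromophenols to ortho-silylaryl triflates.

Step 3
Reactants: 6 nerol
Product: 7 [(2R,3S)-3-methyl-3-(4-methylpent-3-en-1-yl)oxiran-2-yl]methanol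
Conditions: Ti(OiPr)4 (cat.), D-(−)-diethyl tartrate (cat.), t-BuOOH, 4 Å molecular sieves, CH2Cl2, −20 °C
Reagents that add atoms: tert-butyl hydroperoxide, CC(C)(C)OO
Why: Sharpless asymmetric epoxidation, in which the titanium tartrate complex delivers oxygen only to the allylic alkene and, with the D-(−)-tartrate, to the face that gives the (2R,3S)-epoxide, so that both stereocentres of the target are set here by the catalyst while the remote trisubstituted alkene stays untouched.

Step 4
Reactants: 7 [(2R,3S)-3-methyl-3-(4-methylpent-3-en-1-yl)oxiran-2-yl]methanol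
Product: 8 (2R,3S)-3,7-dimethyl-1-(phenylsulfanyl)oct-6-ene-2,3-diol
Conditions: PhSH (slow addition), 0.5 M aq. NaOH, t-BuOH, 75 °C
Reagents that add atoms: thiophenol, Sc1ccccc1
Why: Payne rearrangement with thiolate trapping, in which the alkoxide of 7 equilibrates with the terminal 1,2-epoxy-3-ol by intramolecular SN2 at C2 (inversion at C2, C3 untouched) and thiolate opens the minor terminal epoxide at its unhindered C1.

Step 5
Reactants: 8 (2R,3S)-3,7-dimethyl-1-(phenylsulfanyl)oct-6-ene-2,3-diol
Product: 10 (2S)-6-methyl-2-[(2S)-oxiran-2-yl]hept-5-en-2-ol, via S-methylsulfonium tetrafluoroborate 9 (not isolated)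
Conditions: Me3OBF4, CH2Cl2, 0 °C → rt; then 2 M aq. NaOH, rt
Reagents that add atoms: none
Why: chemoselective S-methylation turns the thioether into a leaving group and the C2 alkoxide displaces methyl phenyl sulfide in a 3-exo-tet intramolecular Williamson closure, a known way from 1-thio-2,3-diols to 1,2-epoxy-3-ols that breaks no bond at either stereocentre (the new descriptor at C2 is a priority effect).

Step 6
Reactants: 10 (2S)-6-methyl-2-[(2S)-oxiran-2-yl]hept-5-en-2-ol
Product: 11 triethyl({(2S)-6-methyl-2-[(2S)-oxiran-2-yl]hept-5-en-2-yl}oxy)silane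
Conditions: TESOTf, 2,6-lutidine, CH2Cl2, −78 °C
Reagents that add atoms: triethylsilyl trifluoromethanesulfonate, CC[Si](CC)(CC)OS(=O)(=O)C(F)(F)F
Why: O-silylation of the hindered tertiary alcohol with a silyl triflate at −78 °C in the presence of excess base, which should leave the epoxide unactivated and removes the only acidic hydrogen before the aryne step.

Step 7
Reactants: 5 3-(methoxymethoxy)-2-(trimethylsilyl)phenyl trifluoromethanesulfonate; 11 triethyl({(2S)-6-methyl-2-[(2S)-oxiran-2-yl]hept-5-en-2-yl}oxy)silane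
Product: 15 (2S)-4-(methoxymethoxy)-2-{(2S)-6-methyl-2-[(triethylsilyl)oxy]hept-5-en-2-yl}-2,3-dihydro-1-benzofuran, via 3-(methoxymethoxy)benzyne 12 (not isolated), via O-aryloxiranium zwitterion 13 (not isolated), via ortho-metallated 2-iodoalkyl aryl ether 14 (not isolated)
Conditions: CsF, 18-crown-6, n-Bu4NI, PhMe, 50 °C; 5 added slowly to 11
Reagents that add atoms: none
Why: Proposed new method: fluoride-induced 1,2-elimination of 5 releases aryne 12, whose carbon remote from the OMOM group is attacked by the oxirane oxygen of 11 to give zwitterion 13 with the carbanion on the carbon flanked by both oxygens; because direct collapse of 13 would need a front-side displacement, iodide opens the activated oxiranium at its CH2 terminus by SN2 (14) and the aryl anion then expels iodide again, so that the three oxirane atoms O–CH–CH2 end up between the two former aryne carbons. The closest known reaction type is the fluoride-triggered insertion of arynes into the benzylic C–O bond of aryl oxiranes to give 2,3-dihydrobenzofurans, together with the three-component couplings of arynes, cyclic ethers and halide; new here is an alkyl-substituted terminal oxirane with a halide relay. The dihydrofuran ring closes by 5-exo-tet attack of the aryl anion on the CH2–I carbon, the O1–C7a bond having been made in the aryne addition. No stereocentre is created: the C2–O bond is never broken, so the configuration of the oxirane carbon is retained, and the silylated carbinol centre is a spectator. The step needs regioselectivity on the aryne, which the inductive effect of the OMOM oxygen next to the triple bond should secure by directing the nucleophile to the distal carbon, and site selectivity in the oxiranium opening, which the unhindered CH2 against a CH next to a fully substituted carbon should secure. It also needs the aryl anion to survive until it alkylates, which the absence of acidic hydrogen (toluene, silylated alcohol) and the reversibility of halide addition to the aryne should provide.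

Step 8
Reactants: 15 (2S)-4-(methoxymethoxy)-2-{(2S)-6-methyl-2-[(triethylsilyl)oxy]hept-5-en-2-yl}-2,3-dihydro-1-benzofuran
Product: 17 1-[(2S)-4-(methoxymethoxy)-2-{(2S)-6-methyl-2-[(triethylsilyl)oxy]hept-5-en-2-yl}-2,3-dihydro-1-benzofuran-5-yl]ethan-1-one, via 5-lithio arene 16 (not isolated)
Conditions: n-BuLi, TMEDA, THF, −78 → 0 °C; then MeC(O)N(OMe)Me, −78 °C → rt; aq. NH4Cl
Reagents that add atoms: N-methoxy-N-methylacetamide, CC(=O)N(C)OC
Why: directed ortho-metalation, in which the OMOM group complexes the base and directs lithiation to C5, its only free ortho position, followed by Weinreb ketone synthesis, whose stable chelated adduct prevents over-addition.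

Step 9
Reactants: 17 1-[(2S)-4-(methoxymethoxy)-2-{(2S)-6-methyl-2-[(triethylsilyl)oxy]hept-5-en-2-yl}-2,3-dihydro-1-benzofuran-5-yl]ethan-1-one; 18 4-(methoxymethoxy)benzaldehyde
Product: 19 (2E)-3-[4-(methoxymethoxy)phenyl]-1-[(2S)-4-(methoxymethoxy)-2-{(2S)-6-methyl-2-[(triethylsilyl)oxy]hept-5-en-2-yl}-2,3-dihydro-1-benzofuran-5-yl]prop-2-en-1-one
Conditions: KOH, EtOH, rt
Reagents that add atoms: none
Why: Claisen–Schmidt condensation, in which the methyl ketone enolate adds to the non-enolisable aldehyde and E1cB dehydration gives the thermodynamically favoured (E)-enone, the MOM and TES ethers being stable to base.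

Step 10
Reactants: 19 (2E)-3-[4-(methoxymethoxy)phenyl]-1-[(2S)-4-(methoxymethoxy)-2-{(2S)-6-methyl-2-[(triethylsilyl)oxy]hept-5-en-2-yl}-2,3-dihydro-1-benzofuran-5-yl]prop-2-en-1-one
Product: 20 (2E)-1-[(2S)-4-hydroxy-2-[(2S)-2-hydroxy-6-methylhept-5-en-2-yl]-2,3-dihydro-1-benzofuran-5-yl]-3-(4-hydroxyphenyl)prop-2-en-1-one
Conditions: 3 M aq. HCl, MeOH/THF, rt; monitored and quenched with aq. NaHCO3
Reagents that add atoms: none
Why: acid-catalysed acetal exchange should remove both MOM groups (the one next to the carbonyl first) and solvolysis should cleave the tertiary triethylsilyl ether, with no C–O bond at C2 or at the carbinol carbon being broken.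

**Compound list**
1 | 2-bromobenzene-1,3-diol | Oc1cccc(O)c1Br | starting material
2 | 2-bromo-3-(methoxymethoxy)phenol | COCOc1cccc(O)c1Br | intermediate
3 | [2-bromo-3-(methoxymethoxy)phenoxy]trimethylsilane | COCOc1cccc(O[Si](C)(C)C)c1Br | intermediate
4 | lithium 3-(methoxymethoxy)-2-(trimethylsilyl)phenoxide | COCOc1cccc([O-])c1[Si](C)(C)C.[Li+] | intermediate
5 | 3-(methoxymethoxy)-2-(trimethylsilyl)phenyl trifluoromethanesulfonate | COCOc1cccc(OS(=O)(=O)C(F)(F)F)c1[Si](C)(C)C | intermediate
6 | nerol, (2Z)-3,7-dimethylocta-2,6-dien-1-ol | CC(C)=CCC/C(C)=C\CO | starting material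
7 | [(2R,3S)-3-methyl-3-(4-methylpent-3-en-1-yl)oxiran-2-yl]methanol | CC(C)=CCC[C@]1(C)O[C@@H]1CO | intermediate
8 | (2R,3S)-3,7-dimethyl-1-(phenylsulfanyl)oct-6-ene-2,3-diol | CC(C)=CCC[C@](C)(O)[C@@H](O)CSc1ccccc1 | intermediate
9 | [(2R,3S)-2,3-dihydroxy-3,7-dimethyloct-6-en-1-yl](methyl)phenylsulfonium tetrafluoroborate | CC(C)=CCC[C@](C)(O)[C@@H](O)C[S+](C)c1ccccc1.F[B-](F)(F)F | intermediate
10 | (2S)-6-methyl-2-[(2S)-oxiran-2-yl]hept-5-en-2-ol | CC(C)=CCC[C@](C)(O)[C@@H]1CO1 | intermediate
11 | triethyl({(2S)-6-methyl-2-[(2S)-oxiran-2-yl]hept-5-en-2-yl}oxy)silane | CC(C)=CCC[C@](C)(O[Si](CC)(CC)CC)[C@@H]1CO1 | intermediate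
12 | 3-(methoxymethoxy)benzyne (1,2-didehydro-3-(methoxymethoxy)benzene) | COCOC1=CC=CC#C1 | intermediate
13 | (2S)-1-[3-(methoxymethoxy)benzen-2-id-1-yl]-2-{(2S)-6-methyl-2-[(triethylsilyl)oxy]hept-5-en-2-yl}oxiran-1-ium (zwitterion) | CC(C)=CCC[C@](C)(O[Si](CC)(CC)CC)[C@@H]1C[O+]1c1cccc(OCOC)[c-]1 | intermediate
14 | caesium 2-({(2R,3S)-1-iodo-3,7-dimethyl-3-[(triethylsilyl)oxy]oct-6-en-2-yl}oxy)-6-(methoxymethoxy)benzen-1-ide | CC(C)=CCC[C@](C)(O[Si](CC)(CC)CC)[C@H](CI)Oc1cccc(OCOC)[c-]1.[Cs+] | intermediate
15 | (2S)-4-(methoxymethoxy)-2-{(2S)-6-methyl-2-[(triethylsilyl)oxy]hept-5-en-2-yl}-2,3-dihydro-1-benzofuran | CC(C)=CCC[C@](C)(O[Si](CC)(CC)CC)[C@@H]1Cc2c(OCOC)cccc2O1 | intermediate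
16 | [(2S)-4-(methoxymethoxy)-2-{(2S)-6-methyl-2-[(triethylsilyl)oxy]hept-5-en-2-yl}-2,3-dihydro-1-benzofuran-5-yl]lithium | CC(C)=CCC[C@](C)(O[Si](CC)(CC)CC)[C@@H]1Cc2c(OCOC)c([Li])ccc2O1 | intermediate
17 | 1-[(2S)-4-(methoxymethoxy)-2-{(2S)-6-methyl-2-[(triethylsilyl)oxy]hept-5-en-2-yl}-2,3-dihydro-1-benzofuran-5-yl]ethan-1-one | CC(C)=CCC[C@](C)(O[Si](CC)(CC)CC)[C@@H]1Cc2c(OCOC)c(C(C)=O)ccc2O1 | intermediate
18 | 4-(methoxymethoxy)benzaldehyde | COCOc1ccc(C=O)cc1 | starting material
19 | (2E)-3-[4-(methoxymethoxy)phenyl]-1-[(2S)-4-(methoxymethoxy)-2-{(2S)-6-methyl-2-[(triethylsilyl)oxy]hept-5-en-2-yl}-2,3-dihydro-1-benzofuran-5-yl]prop-2-en-1-one | CC(C)=CCC[C@](C)(O[Si](CC)(CC)CC)[C@@H]1Cc2c(OCOC)c(C(=O)/C=C/c3ccc(OCOC)cc3)ccc2O1 | intermediate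
20 | (2E)-1-[(2S)-4-hydroxy-2-[(2S)-2-hydroxy-6-methylhept-5-en-2-yl]-2,3-dihydro-1-benzofuran-5-yl]-3-(4-hydroxyphenyl)prop-2-en-1-one | CC(C)=CCC[C@](C)(O)[C@@H]1Cc2c(ccc(C(=O)/C=C/c3ccc(O)cc3)c2O)O1 | target

**Step count**
Total: 10 steps. Longest linear sequence: 8 steps (nerol 6 to 20 through steps 3–10).

**Steps most likely to fail**

Step 7. Several processes may compete:
- capture of the aryne by an ene reaction with the trisubstituted alkene instead of by the weakly nucleophilic oxirane oxygen;
- a semipinacol-type 1,2-shift from the silyloxy-bearing carbon in the activated oxiranium;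
- opening of the oxiranium by fluoride instead of iodide;
- protonation of the aryl anion before it alkylates.

The fallback sets out from 11 and comes back at 15. Commercial 1-bromo-3-(methoxymethoxy)benzene would be deprotonated between bromine and the OMOM group with lithium diisopropylamide (THF, −78 °C) to give [2-bromo-6-(methoxymethoxy)phenyl]lithium F1. This should open 11 at its CH2 terminus in the presence of BF3·OEt2 at −78 °C to give (2S,3S)-1-[2-bromo-6-(methoxymethoxy)phenyl]-3,7-dimethyl-3-[(triethylsilyl)oxy]oct-6-en-2-ol F2. A palladium-catalysed intramolecular C–O coupling of the secondary alcohol with the aryl bromide (Pd(OAc)2, a bulky di-tert-butyl(biaryl)phosphine, Cs2CO3, PhMe, 80 °C) should then close O1–C7a with retention at C2 and give 15. The same three oxirane atoms are thereby set between the same two arene carbons, in two known bond formations instead of one.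

Step 8. Lithiation may lose site selectivity (C7 next to the ring oxygen, or benzylic C3 followed by E1cB opening of the dihydrofuran), and the aryllithium may be quenched by enolisation of the amide. The fallback sets out from 15 and comes back at 20, replacing the anionic acylation by a phenol-directed electrophilic one.
- Acid methanolysis (2 M HCl, MeOH, rt) should give (2S)-2-[(2S)-2-hydroxy-6-methylhept-5-en-2-yl]-2,3-dihydro-1-benzofuran-4-ol F3.
- Magnesium-mediated ortho-formylation (MgCl2, Et3N, paraformaldehyde, MeCN, reflux) can only occur at C5 and should give (2S)-4-hydroxy-2-[(2S)-2-hydroxy-6-methylhept-5-en-2-yl]-2,3-dihydro-1-benzofuran-5-carbaldehyde F4.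
- Excess MeMgBr (THF, 0 °C) should give (2S)-5-(1-hydroxyethyl)-2-[(2S)-2-hydroxy-6-methylhept-5-en-2-yl]-2,3-dihydro-1-benzofuran-4-ol F5 as a mixture of epimers at the new carbinol.
- Benzylic oxidation with MnO2 (CH2Cl2) should give 1-[(2S)-4-hydroxy-2-[(2S)-2-hydroxy-6-methylhept-5-en-2-yl]-2,3-dihydro-1-benzofuran-5-yl]ethan-1-one F6.
- Claisen–Schmidt condensation with 18 (excess KOH, EtOH) should give (2E)-1-[(2S)-4-hydroxy-2-[(2S)-2-hydroxy-6-methylhept-5-en-2-yl]-2,3-dihydro-1-benzofuran-5-yl]-3-[4-(methoxymethoxy)phenyl]prop-2-en-1-one F7.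
- Acid removal of its single MOM group (HCl, MeOH, rt) leads to 20.

Step 10. The aqueous acid may cause cyclisation of the tertiary alcohol onto the protonated trisubstituted alkene, ionisation of the tertiary alcohol, or chalcone-to-flavanone isomerisation before the ring-B MOM ether is fully cleaved. The fallback sets out from 17 and comes back at 20, leaving ring B unprotected so that strong acid is never needed. Claisen–Schmidt condensation of 17 with unprotected 4-hydroxybenzaldehyde (excess 50% aq. KOH, EtOH, rt) should give (2E)-3-(4-hydroxyphenyl)-1-[(2S)-4-(methoxymethoxy)-2-{(2S)-6-methyl-2-[(triethylsilyl)oxy]hept-5-en-2-yl}-2,3-dihydro-1-benzofuran-5-yl]prop-2-en-1-one F8. Buffered methanolysis (pyridinium p-toluenesulfonate, MeOH, 45 °C) should then remove the carbonyl-activated MOM ether and the TES ether to give 20.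

**Further compounds**
F1 | step 7 | [2-bromo-6-(methoxymethoxy)phenyl]lithium | [Li]c1c(Br)cccc1OCOC
F2 | step 7 | (2S,3S)-1-[2-bromo-6-(methoxymethoxy)phenyl]-3,7-dimethyl-3-[(triethylsilyl)oxy]oct-6-en-2-ol | CC(C)=CCC[C@](C)(O[Si](CC)(CC)CC)[C@@H](O)Cc1c(Br)cccc1OCOC
F3 | step 8 | (2S)-2-[(2S)-2-hydroxy-6-methylhept-5-en-2-yl]-2,3-dihydro-1-benzofuran-4-ol | CC(C)=CCC[C@](C)(O)[C@@H]1Cc2c(O)cccc2O1
F4 | step 8 | (2S)-4-hydroxy-2-[(2S)-2-hydroxy-6-methylhept-5-en-2-yl]-2,3-dihydro-1-benzofuran-5-carbaldehyde | CC(C)=CCC[C@](C)(O)[C@@H]1Cc2c(O)c(C=O)ccc2O1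
F5 | step 8 | (2S)-5-(1-hydroxyethyl)-2-[(2S)-2-hydroxy-6-methylhept-5-en-2-yl]-2,3-dihydro-1-benzofuran-4-ol | CC(C)=CCC[C@](C)(O)[C@@H]1Cc2c(O)c(C(C)O)ccc2O1
F6 | step 8 | 1-[(2S)-4-hydroxy-2-[(2S)-2-hydroxy-6-methylhept-5-en-2-yl]-2,3-dihydro-1-benzofuran-5-yl]ethan-1-one | CC(C)=CCC[C@](C)(O)[C@@H]1Cc2c(O)c(C(C)=O)ccc2O1
F7 | step 8 | (2E)-1-[(2S)-4-hydroxy-2-[(2S)-2-hydroxy-6-methylhept-5-en-2-yl]-2,3-dihydro-1-benzofuran-5-yl]-3-[4-(methoxymethoxy)phenyl]prop-2-en-1-one | CC(C)=CCC[C@](C)(O)[C@@H]1Cc2c(O)c(C(=O)/C=C/c3ccc(OCOC)cc3)ccc2O1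
F8 | step 10 | (2E)-3-(4-hydroxyphenyl)-1-[(2S)-4-(methoxymethoxy)-2-{(2S)-6-methyl-2-[(triethylsilyl)oxy]hept-5-en-2-yl}-2,3-dihydro-1-benzofuran-5-yl]prop-2-en-1-one | CC(C)=CCC[C@](C)(O[Si](CC)(CC)CC)[C@@H]1Cc2c(OCOC)c(C(=O)/C=C/c3ccc(O)cc3)ccc2O1
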